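Retrosynthesis: the acid terminus is traced back to the E-methyl group of a prenyl end; the core is then cut at C3a–C4 (six-membered carbocycle), at O1–C7a (dihydrofuran ring) and at C3–C3a (fragment union), which leaves a C6 alkynoic acid and a C15 terminal epoxide.
Forward: the acetylide of the alkynoic acid opens the epoxide (C3–C3a) and the carboxyl group is made into the dimethylamide; a 5-endo-dig hydroalkoxylation closes the dihydrofuran (O1–C7a) and Tf2O activation of the amide closes the carbocycle (C3a–C4); the chain end is oxidised and the silyl ethers are removed last.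
Enabling feature: once O1–C7a exists, C3a is the nucleophilic β-carbon of a cyclic enol ether and the amide carbon C4 hangs on C7a through C7, C6 and C5, so only the six-membered ring can close and the carbonyl can only arise at C4, vinylogous to O1.
Stereochemistry: C7 is carried over from D-glutamic acid as (R)-5-oxotetrahydrofuran-2-carboxylic acid; C2 and the tertiary carbinol come from Sharpless epoxidation of (2Z,6E)-farnesol and a Payne rearrangement that inverts the future C2; the 6E alkene comes from farnesol and the E-enoic acid from the E-selectivity of the SeO2 oxidation.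
Key step: step 12

Remark on numbering: the core carries benzofuranone numbers (O1, C2, C3, C3a, C4–C7, C7a); the chain carries primed farnesane numbers (C1′ = ring C3, C2′ = ring C2, C3′ = tertiary carbinol carbon, C12′ = carboxyl carbon).
Assumption: (2Z,6E)-farnesol is bought as the single geometrical isomer.

Step 1
Reactants: 1 (R)-5-oxotetrahydrofuran-2-carboxylic acid
Product: 2 (R)-5-(hydroxymethyl)dihydrofuran-2(3H)-one
Conditions: BH3·SMe2, THF, 0 °C → rt; MeOH quench
Reagents that add atoms: none
Why: Borane reduces the free carboxylic acid through its acyloxyborane far faster than the lactone carbonyl (chemoselective borane reduction), and the C7 stereocentre is not involved.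

Step 2
Reactants: 2 (R)-5-(hydroxymethyl)dihydrofuran-2(3H)-one
Product: 3 (R)-5-oxotetrahydrofuran-2-carbaldehyde
Conditions: Dess–Martin periodinane, CH2Cl2, 0 °C → rt; filtration, crude product used at once
Reagents that add atoms: none
Why: Dess–Martin oxidation takes the primary alcohol to the aldehyde under neutral conditions, so the α-oxygenated stereocentre is not enolised, and the hydration-prone aldehyde is homologated without storage.

Step 3
Reactants: 3 (R)-5-oxotetrahydrofuran-2-carbaldehyde
Product: 4 (R)-5-ethynyldihydrofuran-2(3H)-one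
Conditions: dimethyl (1-diazo-2-oxopropyl)phosphonate, K2CO3, MeOH, 0 °C → rt
Reagents that add atoms: dimethyl (1-diazo-2-oxopropyl)phosphonate, COP(=O)(OC)C(=[N+]=[N-])C(C)=O (supplies the terminal alkyne carbon)
Why: Ohira–Bestmann (Seyferth–Gilbert) homologation turns the aldehyde into the terminal alkyne that will supply C7a and C3a, a reaction that leaves α-oxygenated stereocentres intact because alkynylation outruns enolisation; lactone opened by methoxide would converge with 4 on the same carboxylate in step 4.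

Step 4
Reactants: 4 (R)-5-ethynyldihydrofuran-2(3H)-one
Product: 7 (R)-4-(tert-butyldimethylsilyloxy)hex-5-ynoic acid, via lithium hydroxy carboxylate 5 (not isolated), via bis-silylated ester 6 (not isolated)
Conditions: LiOH, THF/H2O, 0 °C → rt, evaporate; t-BuMe2SiCl, imidazole, DMF, rt; then K2CO3, MeOH/H2O, rt; pH 4 work-up
Reagents that add atoms: lithium hydroxide, [Li+].[OH-] (one carboxyl oxygen); tert-butyldimethylsilyl chloride, CC(C)(C)[Si](C)(C)Cl
Why: Saponification opens the γ-lactone irreversibly, silylation of the carboxylate salt caps the C7 hydroxyl so that relactonisation is no longer possible, and the labile silyl ester is cleaved selectively by mild base, which frees the carboxyl group needed as an inert lithium carboxylate in step 9.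

Step 5
Reactants: 8 (2Z,6E)-farnesol
Product: 9 [(2R,3S)-3-[(3E)-4,8-dimethylnona-3,7-dien-1-yl]-3-methyloxiran-2-yl]methanol
Conditions: Ti(OiPr)4 (10 mol %), D-(−)-diethyl tartrate (12 mol %), t-BuOOH (2 equiv), 4 Å MS, CH2Cl2, −20 °C
Reagents that add atoms: tert-butyl hydroperoxide, CC(C)(C)OO
Why: Sharpless asymmetric epoxidation is specific for the allylic 2′,3′-alkene, and with a Z-allylic alcohol the D-(−)-tartrate catalyst should deliver oxygen to the face that gives the (2R,3S)-epoxide, which fixes the configuration of the future tertiary carbinol C3′ by reagent control.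

Step 6
Reactants: 9 [(2R,3S)-3-[(3E)-4,8-dimethylnona-3,7-dien-1-yl]-3-methyloxiran-2-yl]methanol
Product: 10 (2R,3S,6E)-3,7,11-trimethyl-1-(phenylsulfanyl)dodeca-6,10-diene-2,3-diol
Conditions: PhSH (slow addition), 0.5 M aq. NaOH, t-BuOH, 75 °C
Reagents that add atoms: thiophenol, Sc1ccccc1
Why: Under aqueous base the 2,3-epoxy alcohol equilibrates by Payne rearrangement (intramolecular SN2 at C2′ with inversion, C3′–O retained) with the terminal 1,2-epoxide, and thiophenoxide intercepts only this unhindered epoxide at C1′ (Curtin–Hammett control), so that C2′ acquires the configuration needed for ring carbon C2.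

Step 7
Reactants: 10 (2R,3S,6E)-3,7,11-trimethyl-1-(phenylsulfanyl)dodeca-6,10-diene-2,3-diol
Product: 12 (2S,5E)-6,10-dimethyl-2-[(2S)-oxiran-2-yl]undeca-5,9-dien-2-ol, via methylsulfonium tetrafluoroborate 11 (not isolated)
Conditions: Me3OBF4, CH2Cl2, 0 °C → rt; then 0.5 M aq. NaOH (1.1 equiv), 0 °C
Reagents that add atoms: none
Why: S-Methylation turns the sulfide into a sulfonium leaving group and the C2′ alkoxide displaces methyl phenyl sulfide in a 3-exo-tet closure that touches neither stereocentre, while the use of only one equivalent of base keeps the tertiary alkoxide from reverting by Payne rearrangement.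

Step 8
Reactants: 12 (2S,5E)-6,10-dimethyl-2-[(2S)-oxiran-2-yl]undeca-5,9-dien-2-ol
Product: 13 triethyl{[(2S,5E)-6,10-dimethyl-2-[(2S)-oxiran-2-yl]undeca-5,9-dien-2-yl]oxy}silane
Conditions: Et3SiOTf, 2,6-lutidine, CH2Cl2, −78 °C
Reagents that add atoms: triethylsilyl trifluoromethanesulfonate, CC[Si](CC)(CC)OS(=O)(=O)C(F)(F)F
Why: Silylation of the hindered tertiary alcohol with the silyl triflate and 2,6-lutidine at low temperature leaves the epoxide intact and blocks the C3′ oxygen against Payne rearrangement in step 9 and against 5-exo attack on the alkyne in step 11.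

Step 9
Reactants: 7 (R)-4-(tert-butyldimethylsilyloxy)hex-5-ynoic acid; 13 triethyl{[(2S,5E)-6,10-dimethyl-2-[(2S)-oxiran-2-yl]undeca-5,9-dien-2-yl]oxy}silane
Product: 15 (4R,8S,9S,12E)-4-(tert-butyldimethylsilyloxy)-8-hydroxy-9,13,17-trimethyl-9-(triethylsilyloxy)octadeca-12,16-dien-5-ynoic acid, via dilithio acetylide carboxylate 14 (not isolated)
Conditions: 7 (1.3 equiv), n-BuLi (2.6 equiv), THF, −78 °C; BF3·OEt2 (2.6 equiv); then 13, −78 °C; aq. NH4Cl, then HCl to pH 4, 0 °C
Reagents that add atoms: none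
Why: Yamaguchi–Hirao alkynylation: the lithium acetylide opens the BF3-activated terminal epoxide at its CH2 terminus C1′ by SN2 attack without touching C2′ or C3′, and the carboxyl group rides as an unreactive lithium carboxylate because an amide or ester carbonyl could itself be alkynylated by the acetylide–BF3 reagent.

Step 10
Reactants: 15 (4R,8S,9S,12E)-4-(tert-butyldimethylsilyloxy)-8-hydroxy-9,13,17-trimethyl-9-(triethylsilyloxy)octadeca-12,16-dien-5-ynoic acid
Product: 16 (4R,8S,9S,12E)-4-(tert-butyldimethylsilyloxy)-8-hydroxy-N,N,9,13,17-pentamethyl-9-(triethylsilyloxy)octadeca-12,16-dien-5-ynamide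
Conditions: Me2NH (2 M in THF), EDC·HCl, HOBt, CH2Cl2, 0 °C → rt
Reagents that add atoms: dimethylamine, CNC
Why: Carbodiimide/HOBt amidation activates only the carboxylic acid, the hindered secondary alcohol beside the quaternary carbon is not acylated, and the dimethylamide so formed is the acyl donor of the key step.

Step 11
Reactants: 16 (4R,8S,9S,12E)-4-(tert-butyldimethylsilyloxy)-8-hydroxy-N,N,9,13,17-pentamethyl-9-(triethylsilyloxy)octadeca-12,16-dien-5-ynamide
Product: 17 (R)-4-(tert-butyldimethylsilyloxy)-4-[(S)-5-[(2S,5E)-6,10-dimethyl-2-(triethylsilyloxy)undeca-5,9-dien-2-yl]-4,5-dihydrofuran-2-yl]-N,N-dimethylbutanamide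
Conditions: Ph3PAuNTf2 (5 mol %), 4 Å MS, THF, rt; Et3N quench; chromatography on Et3N-deactivated silica
Reagents that add atoms: none
Why: Gold-catalysed 5-endo-dig hydroalkoxylation (cycloisomerisation of a 3-alkyn-1-ol) adds the only free hydroxyl group to the activated alkyne at C7a and forms the O1–C7a bond of the 2,3-dihydrofuran, the silylated C3′ oxygen being unable to compete and no stereocentre being created.

Step 12
Reactants: 17 (R)-4-(tert-butyldimethylsilyloxy)-4-[(S)-5-[(2S,5E)-6,10-dimethyl-2-(triethylsilyloxy)undeca-5,9-dien-2-yl]-4,5-dihydrofuran-2-yl]-N,N-dimethylbutanamide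
Product: 20 (2S,7R)-7-(tert-butyldimethylsilyloxy)-2-[(2S,5E)-6,10-dimethyl-2-(triethylsilyloxy)undeca-5,9-dien-2-yl]-3,5,6,7-tetrahydrobenzofuran-4(2H)-one, via O-triflyliminium triflate 18 (not isolated), via bicyclic iminium triflate 19 (not isolated)
Conditions: Tf2O (1.2 equiv), 2,6-di-tert-butyl-4-methylpyridine (3 equiv), CH2Cl2, −78 → 0 °C; then sat. aq. NaHCO3/THF, rt
Reagents that add atoms: water, O
Why: Tf2O O-triflates the tertiary amide to the O-triflyliminium ion 18, the enol ether attacks it through its β-carbon C3a, triflate leaves and the hindered base removes the C3a proton to give the conjugated iminium salt 19, which aqueous hydrogencarbonate hydrolyses at the iminium carbon to the C4 ketone. The closest known reactions are the Vilsmeier–Haack-type cyclisations of Tf2O-activated tertiary amides onto tethered enol ethers and the Vilsmeier formylation of cyclic enol ethers such as glycals, in which the ring oxygen is likewise kept on hydrolysis. The six-membered carbocycle closes in a 6-(enolendo)-exo-trig mode, with the C3a=C7a bond inside the new ring and the iminium C=N bond outside it. No stereocentre is formed: C2, C7 and C3′ are spectators, and the base should take the C3a proton, which is activated by both cationic centres, and not the C7 proton. The step needs site selectivity for C3a over the chain alkenes and over the silyl ether oxygen at C7; enol ether polarisation and the six-membered transition state should secure the first, the bulk of the tert-butyldimethylsilyl group and the low temperature the second. The excess of non-nucleophilic base keeps triflic acid away from the acid-labile enol ether and silyl ethers.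

Step 13
Reactants: 20 (2S,7R)-7-(tert-butyldimethylsilyloxy)-2-[(2S,5E)-6,10-dimethyl-2-(triethylsilyloxy)undeca-5,9-dien-2-yl]-3,5,6,7-tetrahydrobenzofuran-4(2H)-one
Product: 21 (2S,7R)-7-(tert-butyldimethylsilyloxy)-2-[(2S,5E,9E)-11-hydroxy-6,10-dimethyl-2-(triethylsilyloxy)undeca-5,9-dien-2-yl]-3,5,6,7-tetrahydrobenzofuran-4(2H)-one
Conditions: SeO2 (0.3 equiv), t-BuOOH (3 equiv), salicylic acid (0.1 equiv), CH2Cl2, rt
Reagents that add atoms: selenium dioxide, O=[Se]=O (oxygen transfer, catalytic); tert-butyl hydroperoxide, CC(C)(C)OO (reoxidant)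
Why: The catalytic SeO2/t-BuOOH allylic oxidation (ene reaction then [2,3]-sigmatropic shift) prefers the E-methyl group of the terminal, least hindered trisubstituted alkene and sets the E geometry of the future enoic acid, and any enal 22 formed by over-oxidation is carried into step 14.

Step 14
Reactants: 21 (2S,7R)-7-(tert-butyldimethylsilyloxy)-2-[(2S,5E,9E)-11-hydroxy-6,10-dimethyl-2-(triethylsilyloxy)undeca-5,9-dien-2-yl]-3,5,6,7-tetrahydrobenzofuran-4(2H)-one
Product: 22 (2E,6E,10S)-10-[(2S,7R)-7-(tert-butyldimethylsilyloxy)-4-oxo-2,3,4,5,6,7-hexahydrobenzofuran-2-yl]-2,6-dimethyl-10-(triethylsilyloxy)undeca-2,6-dienal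
Conditions: MnO2 (excess), CH2Cl2, rt
Reagents that add atoms: none
Why: MnO2 oxidises only the primary allylic alcohol to the conjugated aldehyde, without isomerising the alkene and without touching the silyl ethers or the vinylogous ester.

Step 15
Reactants: 22 (2E,6E,10S)-10-[(2S,7R)-7-(tert-butyldimethylsilyloxy)-4-oxo-2,3,4,5,6,7-hexahydrobenzofuran-2-yl]-2,6-dimethyl-10-(triethylsilyloxy)undeca-2,6-dienal
Product: 23 (2E,6E,10S)-10-[(2S,7R)-7-(tert-butyldimethylsilyloxy)-4-oxo-2,3,4,5,6,7-hexahydrobenzofuran-2-yl]-2,6-dimethyl-10-(triethylsilyloxy)undeca-2,6-dienoic acid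
Conditions: NaClO2, NaH2PO4, 2-methyl-2-butene, t-BuOH/H2O, rt
Reagents that add atoms: sodium chlorite, [Na+].[O-]Cl=O
Why: Pinnick oxidation converts the enal into the enoic acid in a weakly acidic buffer, 2-methyl-2-butene consumes the hypochlorous acid that would otherwise attack the chain alkene, and the absence of base protects the C7 stereocentre.

Step 16
Reactants: 23 (2E,6E,10S)-10-[(2S,7R)-7-(tert-butyldimethylsilyloxy)-4-oxo-2,3,4,5,6,7-hexahydrobenzofuran-2-yl]-2,6-dimethyl-10-(triethylsilyloxy)undeca-2,6-dienoic acid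
Product: 24 (2E,6E,10S)-10-hydroxy-10-[(2S,7R)-7-hydroxy-4-oxo-2,3,4,5,6,7-hexahydrobenzofuran-2-yl]-2,6-dimethylundeca-2,6-dienoic acid
Conditions: HF·pyridine, pyridine, THF, 0 °C → rt
Reagents that add atoms: none
Why: Fluoride-mediated desilylation with pyridine-buffered HF·pyridine removes the tertiary triethylsilyl and the secondary tert-butyldimethylsilyl ether under non-basic conditions, so that C7, which is the γ-position of the vinylogous ester, is not epimerised and no elimination towards the aromatic benzofuranol is triggered.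

Compound list
1 | (R)-5-oxotetrahydrofuran-2-carboxylic acid | OC(=O)[C@H]1CCC(=O)O1 | starting material
2 | (R)-5-(hydroxymethyl)dihydrofuran-2(3H)-one | OC[C@H]1CCC(=O)O1 | intermediate
3 | (R)-5-oxotetrahydrofuran-2-carbaldehyde | O=C[C@H]1CCC(=O)O1 | intermediate
4 | (R)-5-ethynyldihydrofuran-2(3H)-one | C#C[C@H]1CCC(=O)O1 | intermediate
5 | lithium (R)-4-hydroxyhex-5-ynoate | C#C[C@H](O)CCC(=O)[O-].[Li+] | intermediate
6 | tert-butyldimethylsilyl (R)-4-(tert-butyldimethylsilyloxy)hex-5-ynoate | C#C[C@H](O[Si](C)(C)C(C)(C)C)CCC(=O)O[Si](C)(C)C(C)(C)C | intermediate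
7 | (R)-4-(tert-butyldimethylsilyloxy)hex-5-ynoic acid | C#C[C@H](O[Si](C)(C)C(C)(C)C)CCC(=O)O | intermediate
8 | (2Z,6E)-farnesol | OC/C=C(/C)CC/C=C(\C)CCC=C(C)C | starting material
9 | [(2R,3S)-3-[(3E)-4,8-dimethylnona-3,7-dien-1-yl]-3-methyloxiran-2-yl]methanol | OC[C@H]1O[C@@]1(C)CC/C=C(\C)CCC=C(C)C | intermediate
10 | (2R,3S,6E)-3,7,11-trimethyl-1-(phenylsulfanyl)dodeca-6,10-diene-2,3-diol | C/C(=C\CC[C@](C)(O)[C@@H](O)CSc1ccccc1)CCC=C(C)C | intermediate
11 | [(2R,3S,6E)-2,3-dihydroxy-3,7,11-trimethyldodeca-6,10-dien-1-yl](methyl)phenylsulfonium tetrafluoroborate | C/C(=C\CC[C@](C)(O)[C@@H](O)C[S+](C)c1ccccc1)CCC=C(C)C.F[B-](F)(F)F | intermediate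
12 | (2S,5E)-6,10-dimethyl-2-[(2S)-oxiran-2-yl]undeca-5,9-dien-2-ol | C/C(=C\CC[C@](C)(O)[C@@H]1CO1)CCC=C(C)C | intermediate
13 | triethyl{[(2S,5E)-6,10-dimethyl-2-[(2S)-oxiran-2-yl]undeca-5,9-dien-2-yl]oxy}silane | C/C(=C\CC[C@](C)(O[Si](CC)(CC)CC)[C@@H]1CO1)CCC=C(C)C | intermediate
14 | lithium (R)-4-(tert-butyldimethylsilyloxy)-6-lithiohex-5-ynoate | [Li]C#C[C@H](O[Si](C)(C)C(C)(C)C)CCC(=O)[O-].[Li+] | intermediate
15 | (4R,8S,9S,12E)-4-(tert-butyldimethylsilyloxy)-8-hydroxy-9,13,17-trimethyl-9-(triethylsilyloxy)octadeca-12,16-dien-5-ynoic acid | C/C(=C\CC[C@](C)(O[Si](CC)(CC)CC)[C@@H](O)CC#C[C@H](O[Si](C)(C)C(C)(C)C)CCC(=O)O)CCC=C(C)C | intermediate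
16 | (4R,8S,9S,12E)-4-(tert-butyldimethylsilyloxy)-8-hydroxy-N,N,9,13,17-pentamethyl-9-(triethylsilyloxy)octadeca-12,16-dien-5-ynamide | C/C(=C\CC[C@](C)(O[Si](CC)(CC)CC)[C@@H](O)CC#C[C@H](O[Si](C)(C)C(C)(C)C)CCC(=O)N(C)C)CCC=C(C)C | intermediate
17 | (R)-4-(tert-butyldimethylsilyloxy)-4-[(S)-5-[(2S,5E)-6,10-dimethyl-2-(triethylsilyloxy)undeca-5,9-dien-2-yl]-4,5-dihydrofuran-2-yl]-N,N-dimethylbutanamide | C/C(=C\CC[C@](C)(O[Si](CC)(CC)CC)[C@@H]1CC=C(O1)[C@H](O[Si](C)(C)C(C)(C)C)CCC(=O)N(C)C)CCC=C(C)C | intermediate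
18 | N-[(4R)-4-(tert-butyldimethylsilyloxy)-4-[(5S)-5-[(2S,5E)-6,10-dimethyl-2-(triethylsilyloxy)undeca-5,9-dien-2-yl]-4,5-dihydrofuran-2-yl]-1-(trifluoromethanesulfonyloxy)butylidene]-N-methylmethanaminium trifluoromethanesulfonate | C/C(=C\CC[C@](C)(O[Si](CC)(CC)CC)[C@@H]1CC=C(O1)[C@H](O[Si](C)(C)C(C)(C)C)CCC(OS(=O)(=O)C(F)(F)F)=[N+](C)C)CCC=C(C)C.[O-]S(=O)(=O)C(F)(F)F | intermediate
19 | N-[(2S,7R)-7-(tert-butyldimethylsilyloxy)-2-[(2S,5E)-6,10-dimethyl-2-(triethylsilyloxy)undeca-5,9-dien-2-yl]-3,5,6,7-tetrahydrobenzofuran-4(2H)-ylidene]-N-methylmethanaminium trifluoromethanesulfonate | C/C(=C\CC[C@](C)(O[Si](CC)(CC)CC)[C@@H]1CC2=C(O1)[C@H](O[Si](C)(C)C(C)(C)C)CCC2=[N+](C)C)CCC=C(C)C.[O-]S(=O)(=O)C(F)(F)F | intermediate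
20 | (2S,7R)-7-(tert-butyldimethylsilyloxy)-2-[(2S,5E)-6,10-dimethyl-2-(triethylsilyloxy)undeca-5,9-dien-2-yl]-3,5,6,7-tetrahydrobenzofuran-4(2H)-one | C/C(=C\CC[C@](C)(O[Si](CC)(CC)CC)[C@@H]1CC2=C(O1)[C@H](O[Si](C)(C)C(C)(C)C)CCC2=O)CCC=C(C)C | intermediate
21 | (2S,7R)-7-(tert-butyldimethylsilyloxy)-2-[(2S,5E,9E)-11-hydroxy-6,10-dimethyl-2-(triethylsilyloxy)undeca-5,9-dien-2-yl]-3,5,6,7-tetrahydrobenzofuran-4(2H)-one | C/C(=C\CC[C@](C)(O[Si](CC)(CC)CC)[C@@H]1CC2=C(O1)[C@H](O[Si](C)(C)C(C)(C)C)CCC2=O)CC/C=C(\C)CO | intermediate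
22 | (2E,6E,10S)-10-[(2S,7R)-7-(tert-butyldimethylsilyloxy)-4-oxo-2,3,4,5,6,7-hexahydrobenzofuran-2-yl]-2,6-dimethyl-10-(triethylsilyloxy)undeca-2,6-dienal | C/C(=C\CC[C@](C)(O[Si](CC)(CC)CC)[C@@H]1CC2=C(O1)[C@H](O[Si](C)(C)C(C)(C)C)CCC2=O)CC/C=C(\C)C=O | intermediate
23 | (2E,6E,10S)-10-[(2S,7R)-7-(tert-butyldimethylsilyloxy)-4-oxo-2,3,4,5,6,7-hexahydrobenzofuran-2-yl]-2,6-dimethyl-10-(triethylsilyloxy)undeca-2,6-dienoic acid | C/C(=C\CC[C@](C)(O[Si](CC)(CC)CC)[C@@H]1CC2=C(O1)[C@H](O[Si](C)(C)C(C)(C)C)CCC2=O)CC/C=C(\C)C(=O)O | intermediate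
24 | (2E,6E,10S)-10-hydroxy-10-[(2S,7R)-7-hydroxy-4-oxo-2,3,4,5,6,7-hexahydrobenzofuran-2-yl]-2,6-dimethylundeca-2,6-dienoic acid (CNP0297149.1) | C/C(=C\CC[C@](C)(O)[C@@H]1CC2=C(O1)[C@H](O)CCC2=O)CC/C=C(\C)C(=O)O | target

Total step count: 16. Longest linear sequence: 12 steps (steps 1–4 and 9–16; the farnesol branch, steps 5–8 and 9–16, is equally long).

Steps most likely to fail

Step 12 (key step). The activated amide may be captured by the silyl ether oxygen at C7 (five-membered oxonium, loss of the silyl group, lactone after hydrolysis) faster than by C3a, or acid set free during activation may hydrolyse the enol ether. The fallback changes the oxidation level of the electrophile and sets out from 17. Reduction of the amide with Cp2Zr(H)Cl (THF, rt) should give the aldehyde (R)-4-(tert-butyldimethylsilyloxy)-4-[(S)-5-[(2S,5E)-6,10-dimethyl-2-(triethylsilyloxy)undeca-5,9-dien-2-yl]-4,5-dihydrofuran-2-yl]butanal F1. A Lewis-acid-catalysed intramolecular carbonyl-ene (Prins-type) addition of the enol ether to the aldehyde (Yb(OTf)3 cat., CH2Cl2, 0 °C) would form the same C3a–C4 bond and the same ring and give the allylic alcohol (2S,7R)-7-(tert-butyldimethylsilyloxy)-2-[(2S,5E)-6,10-dimethyl-2-(triethylsilyloxy)undeca-5,9-dien-2-yl]-2,3,4,5,6,7-hexahydrobenzofuran-4-ol F2 as a mixture of C4 epimers. Oxidation with MnO2 (CH2Cl2, rt) would then return to the route at 20.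

Step 9 (fragment union). The lithium carboxylate may bind BF3 and precipitate the dianion so that the epoxide is not opened, or the silyloxy epoxide may rearrange under the Lewis acid before it is attacked. The fallback carries the carboxyl group as an ester and sets out from 7. Esterification with trimethylsilyldiazomethane (MeOH/toluene, 0 °C) should give methyl (R)-4-(tert-butyldimethylsilyloxy)hex-5-ynoate F3. Deprotonation with n-BuLi (1.0 equiv, THF, −78 °C) would give methyl (R)-4-(tert-butyldimethylsilyloxy)-6-lithiohex-5-ynoate F4, which would open 13 under the BF3·OEt2 conditions of step 9 to methyl (4R,8S,9S,12E)-4-(tert-butyldimethylsilyloxy)-8-hydroxy-9,13,17-trimethyl-9-(triethylsilyloxy)octadeca-12,16-dien-5-ynoate F5. Aminolysis with Me2NH and catalytic 1,5,7-triazabicyclo[4.4.0]dec-5-ene (THF, 40 °C) would return to the route at 16, so that 15 and step 10 are bypassed.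

Step 13 (allylic oxidation). The selenium reagent may attack the internal trisubstituted alkene as well as the terminal one, or over-oxidise, so that little of the E-allylic alcohol is obtained from an advanced intermediate. The fallback replaces C–H oxidation by olefin metathesis and sets out from 20. Cross-metathesis with excess methacrolein (second-generation Hoveyda–Grubbs catalyst, CH2Cl2, 40 °C) would exchange the isopropylidene terminus for the (E)-2-methylpropenal unit and return to the route at 22, which replaces steps 13 and 14 by one operation; no compound outside the list arises (none F0).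

Further compounds
F1 | step 12 | (R)-4-(tert-butyldimethylsilyloxy)-4-[(S)-5-[(2S,5E)-6,10-dimethyl-2-(triethylsilyloxy)undeca-5,9-dien-2-yl]-4,5-dihydrofuran-2-yl]butanal | C/C(=C\CC[C@](C)(O[Si](CC)(CC)CC)[C@@H]1CC=C(O1)[C@H](O[Si](C)(C)C(C)(C)C)CCC=O)CCC=C(C)C
F2 | step 12 | (2S,7R)-7-(tert-butyldimethylsilyloxy)-2-[(2S,5E)-6,10-dimethyl-2-(triethylsilyloxy)undeca-5,9-dien-2-yl]-2,3,4,5,6,7-hexahydrobenzofuran-4-ol (C4 epimers) | C/C(=C\CC[C@](C)(O[Si](CC)(CC)CC)[C@@H]1CC2=C(O1)[C@H](O[Si](C)(C)C(C)(C)C)CCC2O)CCC=C(C)C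
F3 | step 9 | methyl (R)-4-(tert-butyldimethylsilyloxy)hex-5-ynoate | C#C[C@H](O[Si](C)(C)C(C)(C)C)CCC(=O)OC
F4 | step 9 | methyl (R)-4-(tert-butyldimethylsilyloxy)-6-lithiohex-5-ynoate | [Li]C#C[C@H](O[Si](C)(C)C(C)(C)C)CCC(=O)OC
F5 | step 9 | methyl (4R,8S,9S,12E)-4-(tert-butyldimethylsilyloxy)-8-hydroxy-9,13,17-trimethyl-9-(triethylsilyloxy)octadeca-12,16-dien-5-ynoate | C/C(=C\CC[C@](C)(O[Si](CC)(CC)CC)[C@@H](O)CC#C[C@H](O[Si](C)(C)C(C)(C)C)CCC(=O)OC)CCC=C(C)C
F0 | step 13 | none | none
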